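We start from a ratio: how fast the substrates take J, against how fast J pairs with itself.

Z 0.20 M; J 0.140 M; E 0.200 M; Q 0.400 M; time 40 h

    Z + J → Z.J (k1 = 8.39 × 10⁻⁴ M⁻¹ s⁻¹)
    E + J → E.J (k2 = 0.00160 M⁻¹ s⁻¹)
    Q + J → Q.J (k3 = 5.34 × 10⁻⁵ M⁻¹ s⁻¹)
    2 J → J2 (k4 = 0.00143 M⁻¹ s⁻¹)

- for a step with 2 of a species take k times the square, and two of it per event
- the reaction counts as stopped when no species that holds the Z changes by six tenths of a point or more over the second half of the time
- run time (flask): 40 h

* which holds at 40 h: what has brought the reaction to rest, or that it has not come to rest (forward and back rates have come level / it is still moving / all of Z has reacted / J has run out first)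
* part of the Z gone at 40 h
* the Z.J standing at 40 h, as a percentage of the Z charged

The charges come first: J stands below Z, E and Q together, so J is the limiting reagent and we hold the substrates at their charges. On that footing the substrates give J a half-life of 0.378 h, far shorter than the run, so J rather than time should end the reaction. But pairing goes with the square of J, so its share shrinks as J falls. We therefore define the crossing: the fraction of its charge at which J pairs as fast as the substrates take it, 1.27. That is above the charge, so the substrates lead from the start. Following J down, our Z.J is the first constant over two times the fourth, 0.293, times the natural log of one plus the inverse crossing, 0.581. This gives 17.0% of the Z charged.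

The forecast says J has run out first, with conv 17.5% and y_P 17.5%, each from 16.5% to 18.5%, a little above ours; of the two answers it says that “conversion and yield are the same number”.

The simulation gives J has run out first, with conv 17.4% and y_P 17.4%, so the forecast holds; conv moves 5 points with J charged at 0.0915 M or 0.198 M. The midpoint of the Z.J turnover comes at 0.333 h, far earlier than 40 h. At the end this flask holds 0% of its J and 83% of its Z, and our 17.0% from the crossing lies below the simulated figure.

In the neighbour charged with 0.35 M of J, the crossing falls to 0.509 of that charge, so pairing leads at first, and the reckoning gives 31.9%. The simulation gives 32.2%.

(The rate constants come from no measurement; the run is a simulation.)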